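**Plan**

1. Retrosynthesis first cuts the four ring–CH2 bonds of the methylene bridges (Mannich-type elimination–addition), leaving two butyrylfilicinic acid end rings and three butyrylphloroglucinol rings.
2. Each end ring is then cut at its C(=O)–C(CH3)2 bond and at the bonds that a dimethylketene-derived cyclobutenone and an ynol ether would supply.
3. Enabling feature: each end ring is a 6,6-dimethylcyclohexa-2,4-dienone with the ring carbonyl C1 next to the quaternary C(CH3)2 and oxygens on C1, C3 and C5. This is the product pattern of 6π closure of a dienylketene ending in an isopropylidene carbon, and the two methyl groups block aromatisation.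
4. Forward: dimethylketene and ethoxyacetylene give a strained cyclobutenone; its ring opening and annulation with a second ynol ether builds the end ring, with the C1–C(CH3)2 bond formed last. Desilylation, oxidation and ether hydrolysis then give butyrylfilicinic acid.
5. Butyrylphloroglucinol (Friedel–Crafts) is turned into its bis-Mannich base and joined to two more units to give the three-ring core; the end-ring Mannich base is then coupled to the two free ring carbons of the core.
6. Stereochemistry: the target is achiral. The only stereocentre on the way (a carbinol carbon) is carried as the racemate and removed by oxidation.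

Key step: step 4

Remark: keto–enol tautomers of the β-triketone and acylphloroglucinol units are treated as one compound, each drawn in one convenient form; ethoxyacetylene is taken as its commercial solution in hexanes.

**Step 1**
Reactants: 1 ethoxyacetylene; 2 butanal
Product: 4 1-ethoxyhex-1-yn-3-ol (racemic), via lithium ethoxyacetylide 3 (not isolated)
Conditions: n-BuLi, THF, −78 °C; then 2, −78 → 0 °C; H2O quench
Reagents that add atoms: none
Why: Deprotonation of the ynol ether C–H and 1,2-addition of the lithium acetylide to the aldehyde (acetylide addition) should give the racemic propargylic alcohol, whose carbinol centre needs no control because it is oxidised away in step 6.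

**Step 2**
Reactants: 4 1-ethoxyhex-1-yn-3-ol
Product: 5 tert-butyl[(1-ethoxyhex-1-yn-3-yl)oxy]dimethylsilane (racemic)
Conditions: TBSCl, imidazole, DMF, 0 °C → rt
Reagents that add atoms: tert-butyl(chloro)dimethylsilane (TBSCl), CC(C)(C)[Si](C)(C)Cl
Why: Standard silylation under basic conditions caps the hydroxyl, which would otherwise trap the ketenes of step 4 as esters, and avoids acid that would rearrange the ynol ether carbinol.

**Step 3**
Reactants: 6 2-methylpropanoyl chloride; 1 ethoxyacetylene (excess)
Product: 8 3-ethoxy-4,4-dimethylcyclobut-2-en-1-one, via dimethylketene 7 (not isolated)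
Conditions: Et3N, Et2O, 0 °C → reflux
Reagents that add atoms: none
Why: Dehydrochlorination gives dimethylketene, which should undergo the polar ketene–ynol ether [2+2] cycloaddition with the nucleophilic CH terminus of 1 bonding to the ketene carbonyl carbon, placing OEt on C3 and the gem-dimethyl carbon on C4.

**Step 4**
Reactants: 8 3-ethoxy-4,4-dimethylcyclobut-2-en-1-one (slight excess); 5 tert-butyl[(1-ethoxyhex-1-yn-3-yl)oxy]dimethylsilane
Product: 12 2-[1-(tert-butyldimethylsilyloxy)butyl]-3,5-diethoxy-6,6-dimethylcyclohexa-2,4-dien-1-one (racemic), via vinylketene 9 (not isolated), via alkenylcyclobutenone 10 (not isolated), via dienylketene 11 (not isolated)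
Conditions: toluene, 90 °C, sealed tube, argon
Reagents that add atoms: none
Why: Heating opens the strained cyclobutenone 8 by conrotatory 4π-electrocyclic cleavage to vinylketene 9, whose ketene C=C adds ynol ether 5 in a polar [2+2] cycloaddition to give the 4-alkenylcyclobutenone 10; a second strain-releasing 4π opening gives dienylketene 11, and its thermal disrotatory 6π-electrocyclization joins the ketene carbon (the future ring carbonyl C1) to the isopropylidene carbon (the future C(CH3)2), closing the six-membered ring. The closest known reaction type is the Danheiser benzannulation in its cyclohexadienone-forming mode for 4,4-disubstituted cyclobutenones, the thermal reverse of the photochemical opening of 6,6-disubstituted cyclohexa-2,4-dienones to dienylketenes. Ring closures: the transient four-membered ring forms by [2+2] cycloaddition and the six-membered ring by 6π-electrocyclization, all six ring atoms lying in the triene–ketene array. No stereocentre is created in 12, because the ring CH of 10 becomes sp2 and the carbinol centre of 5 is carried through unchanged as the racemate. The step needs regioselectivity in the [2+2] event, secured by the oxygen-polarised triple bond of 5 whose nucleophilic carbon (the one remote from OEt) bonds to the electrophilic ketene carbon so that the ring oxygens end up 1,3,5 and the side chain next to C1, and it needs C- rather than O-cyclisation, secured because both enol oxygens are capped as ethyl ethers and the hydroxyl as its silyl ether. The two methyl groups on the terminal carbon make torquoselectivity in the first opening irrelevant and block tautomerisation of 12 to a phenol, while reversible ring opening funnels the alkene geometry of 11 into the isomer that can cyclise.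

**Step 5**
Reactants: 12 2-[1-(tert-butyldimethylsilyloxy)butyl]-3,5-diethoxy-6,6-dimethylcyclohexa-2,4-dien-1-one
Product: 13 3,5-diethoxy-2-(1-hydroxybutyl)-6,6-dimethylcyclohexa-2,4-dien-1-one (racemic)
Conditions: TBAF, THF, 0 °C; H2O work-up
Reagents that add atoms: none
Why: Fluoride-mediated Si–O cleavage (TBAF desilylation) under non-acidic conditions should free the alcohol without touching the two vinylogous ester enol ethers or ionising the carbinol.

**Step 6**
Reactants: 13 3,5-diethoxy-2-(1-hydroxybutyl)-6,6-dimethylcyclohexa-2,4-dien-1-one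
Product: 14 2-butanoyl-3,5-diethoxy-6,6-dimethylcyclohexa-2,4-dien-1-one
Conditions: Dess–Martin periodinane, CH2Cl2, rt
Reagents that add atoms: none
Why: Dess–Martin oxidation of the secondary alcohol to the ketone is mild enough for the dienone bis-enol ether and removes the only stereocentre of the route.

**Step 7**
Reactants: 14 2-butanoyl-3,5-diethoxy-6,6-dimethylcyclohexa-2,4-dien-1-one
Product: 15 butyrylfilicinic acid (2-butanoyl-3,5-dihydroxy-4,4-dimethylcyclohexa-2,5-dien-1-one)
Conditions: 2 M aq. HCl, THF, 60 °C
Reagents that add atoms: water, O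
Why: Acid hydrolysis of the two vinylogous ester ethyl ethers (addition of water at the β-alkoxy enone carbons and loss of ethanol) should unmask the acyl β-triketone, which is stable to aqueous acid.

**Step 8**
Reactants: 16 phloroglucinol; 17 butanoyl chloride
Product: 18 1-(2,4,6-trihydroxyphenyl)butan-1-one
Conditions: AlCl3, PhNO2/CH2Cl2, 0 → 40 °C; aq. HCl work-up
Reagents that add atoms: none
Why: Friedel–Crafts C-acylation of the electron-rich triol should stop at mono-acylation because the first acyl group, held in a hydrogen-bonded chelate, deactivates the ring.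

**Step 9**
Reactants: 18 1-(2,4,6-trihydroxyphenyl)butan-1-one
Product: 19 1-{3,5-bis[(dimethylamino)methyl]-2,4,6-trihydroxyphenyl}butan-1-one
Conditions: CH2(NMe2)2 (2.5 equiv), EtOH, rt → 40 °C
Reagents that add atoms: bis(dimethylamino)methane, CN(C)CN(C)C
Why: Double phenolic Mannich reaction, in which the acidic acylphloroglucinol protonates the aminal to the iminium ion that attacks both remaining nucleophilic ring CH positions.

**Step 10**
Reactants: 19 1-{3,5-bis[(dimethylamino)methyl]-2,4,6-trihydroxyphenyl}butan-1-one; 18 1-(2,4,6-trihydroxyphenyl)butan-1-one (8 equiv, excess recovered)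
Product: 23 1-{3,5-bis[(3-butanoyl-2,4,6-trihydroxyphenyl)methyl]-2,4,6-trihydroxyphenyl}butan-1-one, via quinone methide 20 (not isolated), via mono-coupled Mannich base 21 (not isolated), via second quinone methide 22 (not isolated)
Conditions: 1,4-dioxane, 95 °C, N2 sweep
Reagents that add atoms: none
Why: Thermal loss of dimethylamine from the phenolic Mannich base gives an o-quinone methide that is captured by conjugate (Friedel–Crafts-type Michael) addition of a free ring carbon of 18, twice in succession, the large excess of 18 suppressing chain growth.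

**Step 11**
Reactants: 15 butyrylfilicinic acid
Product: 24 2-butanoyl-6-[(dimethylamino)methyl]-3,5-dihydroxy-4,4-dimethylcyclohexa-2,5-dien-1-one (expected as the zwitterion)
Conditions: CH2(NMe2)2 (1.05 equiv), CH2Cl2, 0 °C → rt
Reagents that add atoms: bis(dimethylamino)methane, CN(C)CN(C)C
Why: Mannich reaction at C6, the only remaining nucleophilic enol carbon of the β-triketone, which is acidic enough to generate the iminium ion from the aminal itself.

**Step 12**
Reactants: 24 2-butanoyl-6-[(dimethylamino)methyl]-3,5-dihydroxy-4,4-dimethylcyclohexa-2,5-dien-1-one (2.2 equiv); 23 1-{3,5-bis[(3-butanoyl-2,4,6-trihydroxyphenyl)methyl]-2,4,6-trihydroxyphenyl}butan-1-one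
Product: 27 target pentamer (end ring–CH2–ring B–CH2–ring C–CH2–ring B–CH2–end ring), via methylene triketone 25 (not isolated), via mono-coupled tetramer 26 (not isolated)
Conditions: 1,4-dioxane, 50 °C, N2 sweep; cold dilute aq. HCl work-up
Reagents that add atoms: none
Why: Retro-Michael loss of dimethylamine from the zwitterionic Mannich base gives the methylene triketone 25, which should be captured by conjugate addition of the only two free aromatic carbons of 23 (quinone methide-type Friedel–Crafts alkylation) to give the symmetric pentamer.

**Compound list**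

1 | ethoxyacetylene (ethoxyethyne) | C#COCC | starting material
2 | butanal | CCCC=O | starting material
3 | lithium ethoxyacetylide | [Li]C#COCC | intermediate
4 | 1-ethoxyhex-1-yn-3-ol (racemic) | CCCC(O)C#COCC | intermediate
5 | tert-butyl[(1-ethoxyhex-1-yn-3-yl)oxy]dimethylsilane (racemic) | CCCC(O[Si](C)(C)C(C)(C)C)C#COCC | intermediate
6 | 2-methylpropanoyl chloride (isobutyryl chloride) | CC(C)C(Cl)=O | starting material
7 | dimethylketene | CC(C)=C=O | intermediate
8 | 3-ethoxy-4,4-dimethylcyclobut-2-en-1-one | CCOC1=CC(=O)C1(C)C | intermediate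
9 | 3-ethoxy-4-methylpenta-1,3-dien-1-one (vinylketene) | CCOC(C=C=O)=C(C)C | intermediate
10 | 2-[1-(tert-butyldimethylsilyloxy)butyl]-3-ethoxy-4-(1-ethoxy-2-methylprop-1-enyl)cyclobut-2-en-1-one (racemic mixture of diastereomers) | CCCC(O[Si](C)(C)C(C)(C)C)C1=C(OCC)C(C(OCC)=C(C)C)C1=O | intermediate
11 | (3E)-2-[1-(tert-butyldimethylsilyloxy)butyl]-3,5-diethoxy-6-methylhepta-1,3,5-trien-1-one (dienylketene, racemic) | CCCC(O[Si](C)(C)C(C)(C)C)C(=C=O)/C(OCC)=C\C(OCC)=C(C)C | intermediate
12 | 2-[1-(tert-butyldimethylsilyloxy)butyl]-3,5-diethoxy-6,6-dimethylcyclohexa-2,4-dien-1-one (racemic) | CCCC(O[Si](C)(C)C(C)(C)C)C1=C(OCC)C=C(OCC)C(C)(C)C1=O | intermediate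
13 | 3,5-diethoxy-2-(1-hydroxybutyl)-6,6-dimethylcyclohexa-2,4-dien-1-one (racemic) | CCCC(O)C1=C(OCC)C=C(OCC)C(C)(C)C1=O | intermediate
14 | 2-butanoyl-3,5-diethoxy-6,6-dimethylcyclohexa-2,4-dien-1-one | CCCC(=O)C1=C(OCC)C=C(OCC)C(C)(C)C1=O | intermediate
15 | butyrylfilicinic acid (2-butanoyl-3,5-dihydroxy-4,4-dimethylcyclohexa-2,5-dien-1-one) | CCCC(=O)C1=C(O)C(C)(C)C(O)=CC1=O | intermediate
16 | phloroglucinol (benzene-1,3,5-triol) | Oc1cc(O)cc(O)c1 | starting material
17 | butanoyl chloride | CCCC(Cl)=O | starting material
18 | 1-(2,4,6-trihydroxyphenyl)butan-1-one | CCCC(=O)c1c(O)cc(O)cc1O | intermediate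
19 | 1-{3,5-bis[(dimethylamino)methyl]-2,4,6-trihydroxyphenyl}butan-1-one | CCCC(=O)c1c(O)c(CN(C)C)c(O)c(CN(C)C)c1O | intermediate
20 | 2-butanoyl-4-[(dimethylamino)methyl]-3,5-dihydroxy-6-methylidenecyclohexa-2,4-dien-1-one (o-quinone methide, one tautomer) | CCCC(=O)C1=C(O)C(CN(C)C)=C(O)C(=C)C1=O | intermediate
21 | 1-{3-[(3-butanoyl-2,4,6-trihydroxyphenyl)methyl]-5-[(dimethylamino)methyl]-2,4,6-trihydroxyphenyl}butan-1-one | CCCC(=O)c1c(O)c(CN(C)C)c(O)c(Cc2c(O)cc(O)c(C(=O)CCC)c2O)c1O | intermediate
22 | 4-butanoyl-2-[(3-butanoyl-2,4,6-trihydroxyphenyl)methyl]-3,5-dihydroxy-6-methylidenecyclohexa-2,4-dien-1-one (o-quinone methide, one tautomer) | CCCC(=O)C1=C(O)C(=C)C(=O)C(Cc2c(O)cc(O)c(C(=O)CCC)c2O)=C1O | intermediate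
23 | 1-{3,5-bis[(3-butanoyl-2,4,6-trihydroxyphenyl)methyl]-2,4,6-trihydroxyphenyl}butan-1-one (three-ring core) | CCCC(=O)c1c(O)c(Cc2c(O)cc(O)c(C(=O)CCC)c2O)c(O)c(Cc2c(O)cc(O)c(C(=O)CCC)c2O)c1O | intermediate
24 | 2-butanoyl-6-[(dimethylamino)methyl]-3,5-dihydroxy-4,4-dimethylcyclohexa-2,5-dien-1-one | CCCC(=O)C1=C(O)C(C)(C)C(O)=C(CN(C)C)C1=O | intermediate
25 | 2-butanoyl-3-hydroxy-4,4-dimethyl-6-methylidenecyclohex-2-ene-1,5-dione (methylene triketone) | CCCC(=O)C1=C(O)C(C)(C)C(=O)C(=C)C1=O | intermediate
26 | mono-coupled tetramer: three-ring core 23 carrying one (3-butanoyl-2,6-dihydroxy-5,5-dimethyl-4-oxocyclohexa-2,5-dienyl)methyl end ring, one outer aromatic CH still free | CCCC(=O)C1=C(O)C(C)(C)C(O)=C(Cc2c(O)c(Cc3c(O)c(Cc4c(O)cc(O)c(C(=O)CCC)c4O)c(O)c(C(=O)CCC)c3O)c(O)c(C(=O)CCC)c2O)C1=O | intermediate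
27 | target: three methylene-linked 3-butanoyl-2,4,6-trihydroxyphenyl rings, each outer one joined through CH2 to a butyrylfilicinic acid end ring (achiral) | CCCC(=O)C1=C(O)C(C)(C)C(O)=C(Cc2c(O)c(Cc3c(O)c(Cc4c(O)c(CC5=C(O)C(C)(C)C(O)=C(C(=O)CCC)C5=O)c(O)c(C(=O)CCC)c4O)c(O)c(C(=O)CCC)c3O)c(O)c(C(=O)CCC)c2O)C1=O | target

**Step count and risks**

Total steps: 12. Longest linear sequence: 8 steps (1, 2, 4, 5, 6, 7, 11, 12).

Steps most likely to fail:

1. Step 4. The [2+2] capture of the vinylketene by the hindered, branched ynol ether may be slow, so that retro-ene fragmentation of the ethyl ynol ether, a 1,5-hydrogen shift from a methyl group of the vinylketene, or ketene dimerisation takes over. Fallback, setting out from 8: annulation with the unhindered parent ethoxyacetylene 1 (toluene, 80 °C, sealed tube) should give 3,5-diethoxy-6,6-dimethylcyclohexa-2,4-dien-1-one F1 by the same ring-opening/[2+2]/6π sequence. Hydrolysis with aqueous HCl in THF gives filicinic acid F2, and Friedel–Crafts C-acylation of F2 with butanoyl chloride 17 and AlCl3 in nitrobenzene installs the side chain at one of its two equivalent enol carbons. This comes back to the route at 15 and moves the acyl introduction from the alkyne partner to a separate acylation.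

2. Step 12. Methylene-bridge scrambling by retro-Michael exchange under the amine released, self-condensation of the methylene triketone, or incomplete alkylation of the two hindered ring positions may erode the coupling. Fallback, setting out from 23, with the roles of the partners inverted: aminomethylation of both free ring carbons of 23 with CH2(NMe2)2 in EtOH should give the bis-Mannich base of the three-ring core F3. Heating F3 with butyrylfilicinic acid 15 (2.2 equiv) in 1,4-dioxane at 80–95 °C lets the aromatic o-quinone methides be captured by the single nucleophilic enol carbon C6 of 15, coming back to the route at 27.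

3. Step 10. Over-alkylation and chain growth, in which product rings compete with 18 for the quinone methides, may give oligomer mixtures. Fallback, setting out from 24 and joining the rings from the outside inwards: warming 24 with excess 18 in 1,4-dioxane should give the two-ring compound flavaspidic acid BB F4, which has a single free aromatic carbon. Two equivalents of F4 are then alkylated by the bis-Mannich base 19 (1,4-dioxane, 95 °C), coming back to the route directly at 27 and bypassing 23.

**Further compounds**

F1 | step 4 | 3,5-diethoxy-6,6-dimethylcyclohexa-2,4-dien-1-one | O=C1C=C(OCC)C=C(OCC)C1(C)C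
F2 | step 4 | filicinic acid (3,5-dihydroxy-4,4-dimethylcyclohexa-2,5-dien-1-one) | CC1(C)C(O)=CC(=O)C=C1O
F3 | step 12 | 1-{3,5-bis[(3-butanoyl-5-[(dimethylamino)methyl]-2,4,6-trihydroxyphenyl)methyl]-2,4,6-trihydroxyphenyl}butan-1-one | CCCC(=O)c1c(O)c(Cc2c(O)c(CN(C)C)c(O)c(C(=O)CCC)c2O)c(O)c(Cc2c(O)c(CN(C)C)c(O)c(C(=O)CCC)c2O)c1O
F4 | step 10 | flavaspidic acid BB (2-butanoyl-6-[(3-butanoyl-2,4,6-trihydroxyphenyl)methyl]-3,5-dihydroxy-4,4-dimethylcyclohexa-2,5-dien-1-one) | CCCC(=O)C1=C(O)C(C)(C)C(O)=C(Cc2c(O)cc(O)c(C(=O)CCC)c2O)C1=O
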